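**Retrosynthetic overview**
1. Bongardol 7 is the tyrosol ester of octacosanoic acid, with the chain numbered from the ester carbonyl C1. Its only ring, the benzene ring, is bought with tyrosol, and no ring is formed in the route.
2. The last-step disconnection is the C8–C9 CH2–CH2 bond, which opens to a C9–C28 eicosyl radical and a C1–C8 7-(arylethoxycarbonyl)heptyl radical. Each radical comes from an acid one carbon longer, heneicosanoic acid 5 and the azelaic half-ester 3. Both acids are activated as N-hydroxyphthalimide esters and joined by Ni-electrocatalytic doubly decarboxylative coupling.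
3. Enabling feature: C8 and C9 lie inside the unbranched, heteroatom-free methylene run C2–C27, so both are plain primary radical sites with no stereo- or regiochemical information, and C8 lies seven CH2 groups from C1, the exact span of the C9 diacid. The 4-hydroxyphenyl ring is easily oxidised but inert to reduction, so the decarboxylative coupling is run cathodically, not anodically, and needs no protecting group.
4. The second disconnection is the ester C1–O bond, made first by chemoselective mono-esterification of azelaic acid 2 with the aliphatic OH of tyrosol 1.

Key step: step 4

Remark: the target has no stereocentre and no stereogenic double bond. It is achiral, the given SMILES defines it fully, and no step needs stereocontrol.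

**Step 1**
Reactants: 1 tyrosol [2-(4-hydroxyphenyl)ethanol]; 2 azelaic acid (nonanedioic acid)
Product: 3 9-[2-(4-hydroxyphenyl)ethoxy]-9-oxononanoic acid (mono-tyrosyl azelate)
Conditions: 2 (4 equiv), p-TsOH·H2O (5 mol %), toluene, Dean–Stark, reflux; NaHCO3 extraction, re-acidification, warm-water wash
Reagents that add atoms: none
Why: Fischer esterification engages only the primary aliphatic OH of 1 because phenols are not esterified under acid-catalysed equilibrium conditions, and the fourfold excess of the symmetrical diacid biases the statistical outcome towards the monoester, which is parted from neutral diester by bicarbonate extraction and from 2 by the water solubility of the diacid.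

**Step 2**
Reactants: 3 9-[2-(4-hydroxyphenyl)ethoxy]-9-oxononanoic acid
Product: 4 1-(1,3-dioxoisoindolin-2-yl) 9-[2-(4-hydroxyphenyl)ethyl] nonanedioate
Conditions: NHPI (1.05 equiv), DIC (1.1 equiv), no DMAP, THF/CH2Cl2, 0 °C to rt
Reagents that add atoms: N-hydroxyphthalimide, O=C1c2ccccc2C(=O)N1O
Why: In this carbodiimide active-ester formation the acidic, α-effect N–OH group of NHPI should intercept the O-acylisourea far faster than the neutral phenol when no acyl-transfer catalyst is present, as in the standard preparation of N-hydroxyimide esters of hydroxyphenylalkanoic acids.

**Step 3**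
Reactants: 5 heneicosanoic acid
Product: 6 1,3-dioxoisoindolin-2-yl heneicosanoate
Conditions: NHPI (1.1 equiv), DIC (1.1 equiv), DMAP (10 mol %), CH2Cl2/THF, 30 °C
Reagents that add atoms: N-hydroxyphthalimide, O=C1c2ccccc2C(=O)N1O
Why: Steglich-type esterification of an unfunctionalised fatty acid with NHPI is routine and should give a crystalline redox-active ester.

**Step 4**
Reactants: 4 1-(1,3-dioxoisoindolin-2-yl) 9-[2-(4-hydroxyphenyl)ethyl] nonanedioate; 6 1,3-dioxoisoindolin-2-yl heneicosanoate
Product: 7 bongardol [2-(4-hydroxyphenyl)ethyl octacosanoate]
Conditions: 4 (3 equiv), 6 (1 equiv), NiCl2·6H2O (20 mol %), 2,2':6',2''-terpyridine (20 mol %), NaI (0.2 M), DMF/THF 2:1, undivided cell, Zn(+)/RVC(−), constant current until both esters are consumed, 35 °C, Ar; 1 M HCl work-up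
Reagents that add atoms: none
Why: This is a Ni-electrocatalytic doubly decarboxylative C(sp3)–C(sp3) cross-coupling of two redox-active esters, the reductive counterpart of the mixed Kolbe electrolysis and precedented for primary–primary pairs: cathodically formed low-valent (terpy)Ni passes one electron to each N-acyloxyphthalimide, whose radical anion breaks its N–O bond and loses CO2 to give the primary eicosyl radical from 6 and the primary 7-(alkoxycarbonyl)heptyl radical from 4. Nickel captures the two radicals in turn and reductive elimination from the dialkylnickel(III) species forms the C8–C9 CH2–CH2 bond, while the zinc anode delivers the two electrons and its cations bind the phthalimide anions. The step closes no ring and creates no stereocentre, so no mode of closure and no facial control are at issue. The selectivity needed is cross- over homo-coupling of two electronically alike primary radicals, which is only statistical; the readily made 4 is therefore used in threefold excess to channel the costlier 6 into the cross-product, and the three possible coupling products carry two, one and no phenolic OH, so they should part cleanly on silica gel. Chemoselectivity is secured by the reductive regime, in which the oxidation-prone 4-hydroxyphenyl ring and the alkyl ester are inert, by the tolerance of the alkylnickel intermediates to protic groups (the catalyst is charged as a hexahydrate), and by hydrogen bonding of the phenolic OH to DMF, which slows hydrogen-atom transfer to the alkyl radicals. In this one operation the C28 chain is completed and the unprotected natural product is delivered.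

**Compound list**
1 | tyrosol, 2-(4-hydroxyphenyl)ethanol | OCCc1ccc(O)cc1 | starting material
2 | azelaic acid, nonanedioic acid | OC(=O)CCCCCCCC(=O)O | starting material
3 | 9-[2-(4-hydroxyphenyl)ethoxy]-9-oxononanoic acid | OC(=O)CCCCCCCC(=O)OCCc1ccc(O)cc1 | intermediate
4 | 1-(1,3-dioxoisoindolin-2-yl) 9-[2-(4-hydroxyphenyl)ethyl] nonanedioate | O=C(CCCCCCCC(=O)OCCc1ccc(O)cc1)ON2C(=O)c3ccccc3C2=O | intermediate
5 | heneicosanoic acid | CCCCCCCCCCCCCCCCCCCCC(=O)O | starting material
6 | 1,3-dioxoisoindolin-2-yl heneicosanoate | CCCCCCCCCCCCCCCCCCCCC(=O)ON1C(=O)c2ccccc2C1=O | intermediate
7 | bongardol, 2-(4-hydroxyphenyl)ethyl octacosanoate | CCCCCCCCCCCCCCCCCCCCCCCCCCCC(=O)OCCc1ccc(O)cc1 | target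

**Total step count:** 4. **Longest linear sequence:** 3 steps (1, 2, 4).

**Steps most likely to fail**

Step 4 (key coupling).
- What may go wrong:
  - statistical homocoupling of each radical;
  - premature reduction or β-hydride loss at nickel;
  - hydrogen-atom transfer from the phenolic O–H to the alkyl radicals;
  - slow acyl transfer from the active esters to the phenol;
  - coating of the cathode by the waxy long-chain material.
- The fallback is anodic instead of cathodic, uses free acids instead of active esters, and masks the phenol. It sets out from 3 and 5 and comes back at 7. Acetylation of the phenolate of 3 with acetic anhydride in ice-cold aqueous NaOH (Chattaway conditions, then acidification) should give 9-[2-(4-acetoxyphenyl)ethoxy]-9-oxononanoic acid F1, whose ring is deactivated towards anodic oxidation. Mixed Kolbe electrolysis of F1 (in excess) with 5 is the classical chain extension of a fatty acid by a diacid half-ester (Pt anode and cathode, MeOH, about 5 % neutralisation with Et3N, high current density, 50 °C). It should form the same C8–C9 bond and give 2-(4-acetoxyphenyl)ethyl octacosanoate F2. Aminolysis of the aryl acetate with pyrrolidine (THF, rt), which leaves the alkyl ester alone, should then release 7.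

Step 2 (activation next to a free phenol).
- What may go wrong: competing acylation of the phenol by the O-acylisourea or by the product active ester, leading to oligomerisation, and rearrangement to the N-acylurea in the absence of DMAP.
- The fallback carries the phenol as a benzyl ether from the outset and frees it after the coupling. It sets out from 2 and 6 and comes back at 7. Commercial 2-[4-(benzyloxy)phenyl]ethanol F3 is esterified with an excess of 2 (DIC, DMAP, CH2Cl2/THF) to 9-{2-[4-(benzyloxy)phenyl]ethoxy}-9-oxononanoic acid F4. This acid can be activated under ordinary DMAP catalysis (NHPI, DIC) to 1-(1,3-dioxoisoindolin-2-yl) 9-{2-[4-(benzyloxy)phenyl]ethyl} nonanedioate F5. Coupling with 6 under the conditions of step 4 should give 2-[4-(benzyloxy)phenyl]ethyl octacosanoate F6, and hydrogenolysis (H2, Pd/C, THF/EtOAc, rt) should give 7.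

Step 1 (mono-esterification).
- What may go wrong: over-esterification at the second carboxyl group, incomplete separation from the excess diacid, and acid-induced self-condensation of the phenethyl alcohol.
- The fallback uses a differentiated diacid in place of statistical desymmetrisation and an enzyme in place of acid. It sets out from 1 and comes back at 3. Commercial 9-(tert-butoxy)-9-oxononanoic acid F7 is esterified with 1 by immobilised Candida antarctica lipase B (Novozym 435, MTBE, 4 Å MS, 45 °C). The lipase acylates only the primary alcohol and should give 1-tert-butyl 9-[2-(4-hydroxyphenyl)ethyl] nonanedioate F8. TFA/CH2Cl2 (0 °C to rt, nitrogen sweep) should then cleave the tert-butyl ester to 3.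

**Further compounds**
F1 | step 4 | 9-[2-(4-acetoxyphenyl)ethoxy]-9-oxononanoic acid | CC(=O)Oc1ccc(CCOC(=O)CCCCCCCC(=O)O)cc1
F2 | step 4 | 2-(4-acetoxyphenyl)ethyl octacosanoate | CCCCCCCCCCCCCCCCCCCCCCCCCCCC(=O)OCCc1ccc(OC(C)=O)cc1
F3 | step 2 | 2-[4-(benzyloxy)phenyl]ethanol | OCCc1ccc(OCc2ccccc2)cc1
F4 | step 2 | 9-{2-[4-(benzyloxy)phenyl]ethoxy}-9-oxononanoic acid | OC(=O)CCCCCCCC(=O)OCCc1ccc(OCc2ccccc2)cc1
F5 | step 2 | 1-(1,3-dioxoisoindolin-2-yl) 9-{2-[4-(benzyloxy)phenyl]ethyl} nonanedioate | O=C(CCCCCCCC(=O)OCCc1ccc(OCc2ccccc2)cc1)ON3C(=O)c4ccccc4C3=O
F6 | step 2 | 2-[4-(benzyloxy)phenyl]ethyl octacosanoate | CCCCCCCCCCCCCCCCCCCCCCCCCCCC(=O)OCCc1ccc(OCc2ccccc2)cc1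
F7 | step 1 | 9-(tert-butoxy)-9-oxononanoic acid | CC(C)(C)OC(=O)CCCCCCCC(=O)O
F8 | step 1 | 1-tert-butyl 9-[2-(4-hydroxyphenyl)ethyl] nonanedioate | CC(C)(C)OC(=O)CCCCCCCC(=O)OCCc1ccc(O)cc1
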